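The easy step came first: target and isomer of the product sit on one reversible step, so I could write their equilibrium share (thermodynamic control) before asking how much of either forms.

    starting material + 2 target → 3 target (k1 = 140 L² mol⁻² min⁻¹, Ea1 = 50.0 kJ mol⁻¹)
    starting material → target (k2 = 1.2 × 10⁻⁴ min⁻¹, Ea2 = 122 kJ mol⁻¹)
    target ⇌ isomer of the product (K3 = 0.39, k3 = 0.24 min⁻¹, Ea3 = 109 kJ mol⁻¹, ΔH3 = −10.0 kJ mol⁻¹)
    2 starting material → homo dimer (k4 = 1.4 L mol⁻¹ min⁻¹, Ea4 = 49.0 kJ mol⁻¹)
    starting material + protic impurity → quenched substrate (k5 = 3.5 L mol⁻¹ min⁻¹, Ea5 = 66.0 kJ mol⁻¹)
    (constants at 70 °C)

- alder: starting material 20 mM (in portions, 4); protic impurity 6.00 mM; temperature 55 °C; time 40 min; the portions of starting material follow each other after 2.0 min, the first at the start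
- oak: starting material 20 mM (in portions, 4); protic impurity 6.00 mM; temperature 70 °C; time 40 min; the portions of starting material follow each other after 2.0 min, the first at the start

- percent here means starting material units held: one homo dimer counts as two
- where a step has two of a species, its rate is k times that concentration squared, and two are used at each turn
- the list of constants is for 70 °C, to be carried to other temperatures by the activation energies and enthalpies

- the flask that comes out highest in share of target in all that became target or isomer of the product, or "all alike" when all lie within 1.5 percentage points (alder / oak / all alike)
- share of target in all that became target or isomer of the product, alder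
- share of target in all that became target or isomer of the product, oak

I carried the equilibrium constant down from 70 °C by the enthalpy, which gave 0.458 for alder.

Equilibrium share s, one over one plus the constant: oak 71.9%, alder 68.6%

Then I asked what feeds the pair. In oak, the uncatalysed step acting on a full charge for the whole time makes a fraction 0.480% of the charge. Even with that much standing as target, the autocatalytic step runs far slower than the uncatalysed one, at 1.08% of its rate. So I let the uncatalysed step feed target, in proportion to the fraction a of starting material.

In a fed pair, isomer of the product follows fresh target with a delay, and I reckoned the share of target to stand above its equilibrium value for that reason. The lag time, one over the sum of the forward and reverse constants of the reversible step, is 1.17 min in oak and 7.50 min in alder.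

Flat feed, share = s + (1 − s)(lag/time)(1 − exp(−time/lag)): oak 72.8%, alder 74.5%

That gap of 1.7 percentage points is wider than the margin, but the flat feed was the weak link, since a falls and the lag acts on recent feed. I replaced the curve by its mean and scaled the excess by r, end feed over mean feed. Dimerisation sets the fall, because at full charge it removes starting material at 0.0560 min⁻¹ in oak, faster than quenching at 0.0210 min⁻¹. I ignored the quenching and the portions, and took a = 1/(1 + G·t/time), with G the dimer rate times the time.

r = G/((1 + G) ln(1 + G)): oak 0.588, alder 0.718

Committed shares: oak 72.4%, alder 72.8%

Their gap of 0.40 points lies inside the margin, so I called the flasks equal.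

The forecast said all alike, with 73.5% for alder (72.8% to 74.2%) and 72.4% for oak (72.1% to 72.7%), on the ground that “the slower isomerisation lags the fresh feed by roughly 5 points”. My alder figure stood lower than its 73.5%.

The simulation gave 73.5% for alder and 72.4% for oak, so the answer was all alike. In oak, the relaxation half-life of 0.810 min is short against the time of 40 min, and the share of 72.4% there stood 0.50 points above my equilibrium share. The repeat of oak at 45 °C has a lag of 28.5 min, longer than in oak. With 66.1% as its equilibrium share, the flat-feed rule gives 84.3%, and that flask stood at 84.0%.

The constants were chosen freely, and the outcome is calculated.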